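Assumption: the target has no stereocentre and no stereogenic double bond, so it is achiral and needs no enantiocontrol. Racemic, non-isolated intermediates are written without stereodescriptors; the only descriptor used is E for the chalcone.

**Retrosynthetic overview**
1. Target 16 ⇐ pentamethoxyflavone 14 (peri-selective 5-O-demethylation) ⇐ flavonol 13 (O-methylation) ⇐ flavone 11 (C3 oxygenation via the 2,3-epoxide).
2. Ring C, the only ring built, ⇐ chalcone 8 by oxa-Michael closure and dehydrogenation; rings A and B come preformed.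
3. Chalcone 8 ⇐ Cα=Cβ disconnection: Claisen–Schmidt aldol condensation of acetophenone 5 with benzaldehyde 6 (key C–C bond).
4. Acetophenone 5 ⇐ 3,4,5-trimethoxyphenol 1 by C-acetylation, ring bromination and Cu-catalysed methoxylation.

**Route**

Step 1
Reactants: 1 3,4,5-trimethoxyphenol
Product: 3 1-(6-hydroxy-2,3,4-trimethoxyphenyl)ethanone, via difluoroboron chelate 2 (not isolated)
Conditions: AcOH (2 equiv), BF3·OEt2 (3 equiv), 90 °C, 2 h; then H2O, 60 °C
Reagents that add atoms: acetic acid CC(=O)O
Why: BF3-mediated Friedel–Crafts (Fries-type) C-acylation of the symmetrical, strongly activated phenol occurs at either of the two equivalent positions ortho to OH, the ketone being held as its O,O-difluoroboron chelate until aqueous hydrolysis.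

Step 2
Reactants: 3 1-(6-hydroxy-2,3,4-trimethoxyphenyl)ethanone
Product: 4 1-(3-bromo-2-hydroxy-4,5,6-trimethoxyphenyl)ethanone
Conditions: NBS (1.05 equiv), MeCN, 0 °C → rt, 1 h
Reagents that add atoms: N-bromosuccinimide O=C1CCC(=O)N1Br
Why: Electrophilic aromatic bromination takes the single remaining ring C–H (ortho to OH and OMe), which is far more reactive than the ketone α-position.

Step 3
Reactants: 4 1-(3-bromo-2-hydroxy-4,5,6-trimethoxyphenyl)ethanone
Product: 5 1-(2-hydroxy-3,4,5,6-tetramethoxyphenyl)ethanone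
Conditions: NaOMe (6 equiv, 5 M in MeOH), CuBr (20 mol %), DMF, 110 °C, N2, 8 h; then 2 M HCl
Reagents that add atoms: sodium methoxide [Na+].[O-]C
Why: Ullmann-type copper-catalysed methoxylation replaces the aryl bromide, and the substrate reacts as its phenoxide, which damps enolate self-condensation of the acetyl group.

Step 4
Reactants: 5 1-(2-hydroxy-3,4,5,6-tetramethoxyphenyl)ethanone; 6 benzaldehyde
Product: 8 (E)-1-(2-hydroxy-3,4,5,6-tetramethoxyphenyl)-3-phenylprop-2-en-1-one, via aldol adduct 7 (not isolated)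
Conditions: PhCHO (1.2 equiv), 50% aq. KOH, EtOH, rt, 36 h; then cold 2 M HCl
Reagents that add atoms: none
Why: Claisen–Schmidt crossed aldol condensation joins the methyl-ketone enolate to non-enolisable benzaldehyde, and E1cB dehydration of the β-hydroxy ketone gives the conjugated, thermodynamically favoured E-enone.

Step 5
Reactants: 8 (E)-1-(2-hydroxy-3,4,5,6-tetramethoxyphenyl)-3-phenylprop-2-en-1-one
Product: 11 5,6,7,8-tetramethoxyflavone, via flavanone 9 (not isolated), via 3-iodoflavanone 10 (not isolated)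
Conditions: I2 (10 mol %), DMSO, 130 °C, 2–3 h; aq. Na2S2O3 work-up
Reagents that add atoms: none
Why: Iodine-catalysed oxidative cyclisation proceeds by intramolecular oxa-Michael addition of the 2'-OH, α-iodination and HI elimination (DMSO reoxidises HI to I2), so the transient flavanone stereocentre is erased on aromatisation.

Step 6
Reactants: 11 5,6,7,8-tetramethoxyflavone
Product: 13 3-hydroxy-5,6,7,8-tetramethoxyflavone, via flavone 2,3-epoxide 12 (not isolated)
Conditions: DMDO (ca. 0.07 M in acetone, 4 equiv in portions), CH2Cl2, 0 °C → rt, dark, 24–48 h; evaporate; p-TsOH·H2O (5 mol %), CH2Cl2, rt, 1 h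
Reagents that add atoms: dimethyldioxirane CC1(C)OO1
Why: Electrophilic epoxidation of the enol-ether-like C2=C3 bond is followed by acid-catalysed epoxide opening at C2 (oxocarbenium) and loss of H-3, giving the aromatic flavonol with loss of the transient stereocentres.

Step 7
Reactants: 13 3-hydroxy-5,6,7,8-tetramethoxyflavone
Product: 14 3,5,6,7,8-pentamethoxyflavone
Conditions: MeI (3 equiv), K2CO3 (3 equiv), acetone, reflux, 6 h
Reagents that add atoms: iodomethane CI
Why: Williamson O-methylation of the only free, acidic hydroxyl (3-OH) is unambiguous.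

Step 8
Reactants: 14 3,5,6,7,8-pentamethoxyflavone
Product: 16 5-hydroxy-3,6,7,8-tetramethoxyflavone, via dichloroboron chelate 15 (not isolated)
Conditions: BCl3 (1.0 M in CH2Cl2, 1.3 equiv), CH2Cl2, −78 → 0 °C, 1–2 h; then H2O / 1 M HCl, rt
Reagents that add atoms: none
Why: Chelation-controlled Lewis-acid ether cleavage: boron bridges C4=O and the peri 5-oxygen in a six-membered chelate, chloride removes that methyl by SN2, and hydrolysis frees the hydrogen-bonded 5-OH while the other methoxy groups survive at ≤ 0 °C.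

**Compound list**
1 | 3,4,5-trimethoxyphenol | COc1cc(O)cc(OC)c1OC | starting material
2 | (2-acetyl-3,4,5-trimethoxyphenoxy)difluoroborane, O,O-chelate of 3 (C=O→B dative bond not drawn; not isolated) | CC(=O)c1c(OB(F)F)cc(OC)c(OC)c1OC | intermediate
3 | 1-(6-hydroxy-2,3,4-trimethoxyphenyl)ethanone | CC(=O)c1c(O)cc(OC)c(OC)c1OC | intermediate
4 | 1-(3-bromo-2-hydroxy-4,5,6-trimethoxyphenyl)ethanone | CC(=O)c1c(O)c(Br)c(OC)c(OC)c1OC | intermediate
5 | 1-(2-hydroxy-3,4,5,6-tetramethoxyphenyl)ethanone | CC(=O)c1c(O)c(OC)c(OC)c(OC)c1OC | intermediate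
6 | benzaldehyde | O=Cc1ccccc1 | starting material
7 | 3-hydroxy-1-(2-hydroxy-3,4,5,6-tetramethoxyphenyl)-3-phenylpropan-1-one (racemic aldol adduct; not isolated) | O=C(CC(O)c1ccccc1)c1c(O)c(OC)c(OC)c(OC)c1OC | intermediate
8 | (E)-1-(2-hydroxy-3,4,5,6-tetramethoxyphenyl)-3-phenylprop-2-en-1-one (2'-hydroxy-3',4',5',6'-tetramethoxychalcone) | O=C(/C=C/c1ccccc1)c1c(O)c(OC)c(OC)c(OC)c1OC | intermediate
9 | 5,6,7,8-tetramethoxyflavanone (racemic; not isolated) | O=C1CC(c2ccccc2)Oc2c1c(OC)c(OC)c(OC)c2OC | intermediate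
10 | 3-iodo-5,6,7,8-tetramethoxyflavanone (racemic, diastereomer mixture; not isolated) | O=C1C(I)C(c2ccccc2)Oc2c1c(OC)c(OC)c(OC)c2OC | intermediate
11 | 5,6,7,8-tetramethoxyflavone (5,6,7,8-tetramethoxy-2-phenyl-4H-chromen-4-one) | O=c1cc(-c2ccccc2)oc2c1c(OC)c(OC)c(OC)c2OC | intermediate
12 | 2,3-epoxy-5,6,7,8-tetramethoxyflavanone (flavone 2,3-epoxide, racemic; not isolated) | O=C1C2OC2(c2ccccc2)Oc2c1c(OC)c(OC)c(OC)c2OC | intermediate
13 | 3-hydroxy-5,6,7,8-tetramethoxyflavone | O=c1c(O)c(-c2ccccc2)oc2c1c(OC)c(OC)c(OC)c2OC | intermediate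
14 | 3,5,6,7,8-pentamethoxyflavone | COc1c(-c2ccccc2)oc2c(OC)c(OC)c(OC)c(OC)c2c1=O | intermediate
15 | dichloro[(3,6,7,8-tetramethoxy-4-oxo-2-phenyl-4H-chromen-5-yl)oxy]borane, chelated to C4=O (dative bond not drawn; not isolated) | COc1c(-c2ccccc2)oc2c(OC)c(OC)c(OC)c(OB(Cl)Cl)c2c1=O | intermediate
16 | 5-hydroxy-3,6,7,8-tetramethoxyflavone (5-hydroxy-3,6,7,8-tetramethoxy-2-phenyl-4H-chromen-4-one) | COc1c(OC)c(O)c2c(=O)c(OC)c(-c3ccccc3)oc2c1OC | target

**Totals**
Total step count: 8. Longest linear sequence: 8 steps (1 → 16); benzaldehyde 6 enters at step 4.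

**Three steps most likely to fail, with fallbacks**

Step 3 (Cu-catalysed methoxylation; risks are hydrodebromination back to 3 and base-induced condensation of the acetyl group). The fallback sets out from ketone 3 and installs the extra oxygen by formylation and oxidation instead of C–O coupling. Rieche formylation (Cl2CHOMe, TiCl4, CH2Cl2, 0 °C) at the single free ring position gives 3-acetyl-2-hydroxy-4,5,6-trimethoxybenzaldehyde F1. Dakin oxidation (30% H2O2, aq. NaOH, 0 °C → rt, N2) takes the aldehyde, which reacts much faster than the ketone, through 3-acetyl-2-hydroxy-4,5,6-trimethoxyphenyl formate F2, hydrolysed in the same flask, to the catechol 1-(2,3-dihydroxy-4,5,6-trimethoxyphenyl)ethanone F3. The dianion of the catechol (NaH 2.1 equiv, DMSO) is methylated with MeI (1.0 equiv) at the more nucleophilic, non-chelated 3-oxygen, and the route is rejoined at ketone 5.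

Step 6 (DMDO epoxidation and rearrangement; risks are slow epoxidation of the vinylogous ester and oxidation of the electron-rich A ring). The fallback sets out from flavone 11 and uses C3 metalation, borylation and oxidation. LDA (1.2 equiv, THF, −78 °C) deprotonates C3 to give 3-lithio-5,6,7,8-tetramethoxyflavone F4. This is trapped with B(OMe)3 as dimethyl (5,6,7,8-tetramethoxy-4-oxo-2-phenyl-4H-chromen-3-yl)boronate F5. Oxidation in the same flask (AcOH, 30% H2O2, 0 °C → rt) converts the C–B bond into C–OH, and the route is rejoined at flavonol 13.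

Step 8 (selective 5-O-demethylation; risk is competing cleavage of the 3-OMe or 6-OMe group). The fallback sets out from flavonol 13 and reverses the order of events, so that no 3-OMe is present during the ether cleavage. HBr (33% in AcOH, rt → 40 °C) removes the carbonyl-activated 5-methyl group and gives 3,5-dihydroxy-6,7,8-trimethoxyflavone F6. The more acidic, more reactive 3-OH is then methylated selectively (Me2SO4 1.05 equiv, K2CO3 1.1 equiv, acetone, rt) while the strongly hydrogen-bonded 5-OH stays free, and the route is rejoined at target 16.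

**Further compounds**
F1 | step 3 | 3-acetyl-2-hydroxy-4,5,6-trimethoxybenzaldehyde | CC(=O)c1c(O)c(C=O)c(OC)c(OC)c1OC
F2 | step 3 | 3-acetyl-2-hydroxy-4,5,6-trimethoxyphenyl formate (not isolated) | CC(=O)c1c(O)c(OC=O)c(OC)c(OC)c1OC
F3 | step 3 | 1-(2,3-dihydroxy-4,5,6-trimethoxyphenyl)ethanone | CC(=O)c1c(O)c(O)c(OC)c(OC)c1OC
F4 | step 6 | 3-lithio-5,6,7,8-tetramethoxyflavone (not isolated) | [Li]c1c(-c2ccccc2)oc2c(OC)c(OC)c(OC)c(OC)c2c1=O
F5 | step 6 | dimethyl (5,6,7,8-tetramethoxy-4-oxo-2-phenyl-4H-chromen-3-yl)boronate (not isolated) | COB(OC)c1c(-c2ccccc2)oc2c(OC)c(OC)c(OC)c(OC)c2c1=O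
F6 | step 8 | 3,5-dihydroxy-6,7,8-trimethoxyflavone | O=c1c(O)c(-c2ccccc2)oc2c(OC)c(OC)c(OC)c(O)c12
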